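**Retrosynthetic overview**

1. Numbering (germacrane/eudesmane) used throughout: C10 = quaternary ether carbon (14‑CH3), C5 = the other ether carbon, C4 = CHCH3, C6 = CH2, C7–C11–C12(=O)–O–C8 = lactone, C13 = exocyclic CH2, C9 = acyloxy carbon; β = face of the 14‑methyl. Last disconnections: the C9 ester and the C11=C13 methylene.
2. Key disconnection: the ether oxygen is taken out from between C5 and C10 of the 11‑oxabicyclo[4.4.1]undecane core. Both oxepanes are traced back to the two cyclohexanes of a eudesmane‑type decalin with a C5–C10 bond and a ring‑fusion hydroperoxide at C5 (Criegee 1,2‑shift of C10 to oxygen, then hydride at C5).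
3. Enabling feature: the ether carbons C5 and C10 lie 1,6 across the cyclodecane, so they are the two adjacent ring‑fusion atoms of a decalin. C10 is fully substituted (best migrating group, migrates with retention), and the one‑atom bridge allows only one configuration at C5, so both C5 epimers of the hydroperoxide converge.
4. The hydroperoxide comes from the Δ5 alkene (Co‑catalysed hydroperoxidation). Ring B is closed by RCM (C5=C6) after the two halves are joined at the quaternary C10–C9 bond by allylboration of a trans‑vinyl lactone aldehyde.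
5. Ring order: lactone (from (R)‑5‑(hydroxymethyl)butenolide) and ring A (from cis‑2,6‑dimethylcyclohexanone, desymmetrised) are bought in; ring B by RCM; both seven‑membered oxacycles together in the key step.

Key step: step 13

Assumption: the (S,S)‑amide base is taken to remove the α‑proton at the (R)‑configured carbon of meso ketone 1, leaving the (S) centre (if the sense is the reverse, the (R,R)‑amide is used and nothing else changes); (R)‑butenolide 5 and (R)‑2‑methylbutanoic acid 24 are taken as purchasable single enantiomers.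

**Route**

Step 1
Reactants: 1 cis‑2,6‑dimethylcyclohexanone
Product: 3 (6S)‑2,6‑dimethylcyclohex‑1‑en‑1‑yl trifluoromethanesulfonate, via lithium enolate 2 (not isolated)
Conditions: (S,S)‑bis(1‑phenylethyl)amine, n‑BuLi, LiCl, THF, −78 °C; then PhNTf2, −78 → 0 °C
Reagents that add atoms: N‑phenylbis(trifluoromethanesulfonimide), O=S(=O)(N(c1ccccc1)S(=O)(=O)C(F)(F)F)C(F)(F)F
Why: Desymmetrising deprotonation of the meso ketone by a chiral lithium amide should remove one enantiotopic α‑proton so that the untouched CHMe centre (future C4) is S, and O‑sulfonylation of the enolate fixes the double bond (enol triflate formation).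

Step 2
Reactants: 3 (6S)‑2,6‑dimethylcyclohex‑1‑en‑1‑yl trifluoromethanesulfonate
Product: 4 2‑{[(6S)‑2,6‑dimethylcyclohex‑1‑en‑1‑yl]methyl}‑4,4,5,5‑tetramethyl‑1,3,2‑dioxaborolane
Conditions: ICH2Bpin, Zn dust, THF, rt (gives IZnCH2Bpin); then 3, Pd(PPh3)4 (5 mol %), THF, 50 °C
Reagents that add atoms: 2‑(iodomethyl)‑4,4,5,5‑tetramethyl‑1,3,2‑dioxaborolane, ICB1OC(C)(C)C(C)(C)O1
Why: Negishi coupling of the alkenyl triflate with the (borylmethyl)zinc reagent should give the allylboronate without touching the allylic stereocentre.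

Step 3
Reactants: 5 (5R)‑5‑(hydroxymethyl)furan‑2(5H)‑one
Product: 6 (5R)‑5‑{[(tert‑butyldiphenylsilyl)oxy]methyl}furan‑2(5H)‑one
Conditions: TBDPSCl, imidazole, CH2Cl2, 0 °C → rt
Reagents that add atoms: tert‑butyl(chloro)diphenylsilane, CC(C)(C)[Si](Cl)(c1ccccc1)c1ccccc1
Why: Silylation of the primary alcohol; no stereocentre is touched.

Step 4
Reactants: 6 (5R)‑5‑{[(tert‑butyldiphenylsilyl)oxy]methyl}furan‑2(5H)‑one
Product: 7 (4S,5R)‑5‑{[(tert‑butyldiphenylsilyl)oxy]methyl}‑4‑ethenyloxolan‑2‑one (4,5‑trans)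
Conditions: CH2=CHMgBr, CuI (15 mol %), THF, −78 → −40 °C; aqueous work‑up
Reagents that add atoms: vinylmagnesium bromide, C=C[Mg]Br
Why: Copper‑catalysed conjugate addition to the butenolide should occur anti to the C5 silyloxymethyl group and so set the 4,5‑trans relationship (future C7/C8).

Step 5
Reactants: 7 (4S,5R)‑5‑{[(tert‑butyldiphenylsilyl)oxy]methyl}‑4‑ethenyloxolan‑2‑one
Product: 8 (4S,5R)‑4‑ethenyl‑5‑(hydroxymethyl)oxolan‑2‑one
Conditions: HF·pyridine, THF, 0 °C → rt
Reagents that add atoms: none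
Why: Fluoride cleavage of the silyl ether, to which the lactone and the alkene are inert.

Step 6
Reactants: 8 (4S,5R)‑4‑ethenyl‑5‑(hydroxymethyl)oxolan‑2‑one
Product: 9 (2R,3S)‑3‑ethenyl‑5‑oxooxolane‑2‑carbaldehyde (2,3‑trans)
Conditions: Dess–Martin periodinane, CH2Cl2, 0 °C → rt; used without storage
Reagents that add atoms: none
Why: Dess–Martin oxidation of the primary alcohol under non‑basic conditions should leave the α‑oxygenated centre (future C8) unepimerised.

Step 7
Reactants: 4 2‑{[(6S)‑2,6‑dimethylcyclohex‑1‑en‑1‑yl]methyl}‑4,4,5,5‑tetramethyl‑1,3,2‑dioxaborolane and 9 (2R,3S)‑3‑ethenyl‑5‑oxooxolane‑2‑carbaldehyde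
Product: 10 (4S,5R)‑4‑ethenyl‑5‑{[(1S,3S)‑1,3‑dimethyl‑2‑methylidenecyclohexyl](hydroxy)methyl}oxolan‑2‑one (both carbinol epimers at C9)
Conditions: Sc(OTf)3 (10 mol %), CH2Cl2, −78 → −20 °C; aq. NaHCO3
Reagents that add atoms: none
Why: Lewis‑acid‑catalysed allylboration through a closed six‑membered transition state with allylic transposition joins the two halves at the quaternary C10–C9 bond; boron and aldehyde should stay on the ring face opposite to the pseudoaxial C4 methyl (A1,2 strain), which places the new bond trans to that methyl (10‑Me cis to 4‑Me), while the carbinol centre is left uncontrolled because step 8 removes it.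

Step 8
Reactants: 10 (4S,5R)‑4‑ethenyl‑5‑{[(1S,3S)‑1,3‑dimethyl‑2‑methylidenecyclohexyl](hydroxy)methyl}oxolan‑2‑one
Product: 11 (4S,5R)‑5‑[(1S,3S)‑1,3‑dimethyl‑2‑methylidenecyclohexane‑1‑carbonyl]‑4‑ethenyloxolan‑2‑one
Conditions: Dess–Martin periodinane, CH2Cl2, rt
Reagents that add atoms: none
Why: Dess–Martin oxidation converges both carbinol epimers to one ketone; C10 is quaternary, so the β,γ‑unsaturated ketone cannot move into conjugation.

Step 9
Reactants: 11 (4S,5R)‑5‑[(1S,3S)‑1,3‑dimethyl‑2‑methylidenecyclohexane‑1‑carbonyl]‑4‑ethenyloxolan‑2‑one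
Product: 12 (4S,7S,8R,10S)‑4,10‑dimethyl‑9‑oxo‑13‑nor‑eudesm‑5‑en‑12,8‑olide (4β,10β‑dimethyl; trans‑fused lactone: 7β‑C11 and 8α‑O)
Conditions: Hoveyda–Grubbs 2nd‑generation catalyst (10 mol %), toluene (0.002 M), 80 °C
Reagents that add atoms: none
Why: Ring‑closing metathesis of the vinyl group with the 1,1‑disubstituted exocyclic alkene should close ring B as a six‑membered trisubstituted cycloalkene (C5=C6) with loss of ethene.

Step 10
Reactants: 12 (4S,7S,8R,10S)‑4,10‑dimethyl‑9‑oxo‑13‑nor‑eudesm‑5‑en‑12,8‑olide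
Product: 13 (4S,7S,8R,9R,10S)‑9β‑hydroxy‑4,10‑dimethyl‑13‑nor‑eudesm‑5‑en‑12,8‑olide
Conditions: NaBH4, MeOH–CH2Cl2, −40 °C
Reagents that add atoms: none
Why: Axial hydride delivery to the C9 ketone from the α face, opposite to the axial C10 methyl, should give the equatorial 9β‑alcohol (the sense known for borohydride reduction of angular‑methyl decalones) and leaves the lactone untouched.

Step 11
Reactants: 13 (4S,7S,8R,9R,10S)‑9β‑hydroxy‑4,10‑dimethyl‑13‑nor‑eudesm‑5‑en‑12,8‑olide
Product: 14 (4S,7S,8R,9R,10S)‑9β‑(tert‑butyldimethylsilyloxy)‑4,10‑dimethyl‑13‑nor‑eudesm‑5‑en‑12,8‑olide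
Conditions: TBSOTf, 2,6‑lutidine, CH2Cl2, 0 °C
Reagents that add atoms: tert‑butyldimethylsilyl trifluoromethanesulfonate, CC(C)(C)[Si](C)(C)OS(=O)(=O)C(F)(F)F
Why: Silyl triflate silylation of the hindered secondary alcohol; a silyl ether is chosen over the final ester so that the C9 oxygen retards C10 migration in step 13 as little as possible and the ester stereocentre is not exposed to LDA in step 14.

Step 12
Reactants: 14 (4S,7S,8R,9R,10S)‑9β‑(tert‑butyldimethylsilyloxy)‑4,10‑dimethyl‑13‑nor‑eudesm‑5‑en‑12,8‑olide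
Product: 16 (4S,7R,8R,9R,10R)‑5‑hydroperoxy‑9β‑(tert‑butyldimethylsilyloxy)‑4,10‑dimethyl‑13‑nor‑eudesman‑12,8‑olide (both C5 epimers), via triethylsilyl peroxide 15 (not isolated)
Conditions: Co(thd)2 (10 mol %), Et3SiH, O2 (1 atm), 1,2‑dichloroethane, rt; then MeOH, HCl (cat.), 0 °C
Reagents that add atoms: dioxygen, O=O
Why: Mukaiyama–Isayama hydroperoxidation: cobalt hydride transfers H to C6, the tertiary C5 radical is trapped by O2 and the silyl peroxide is methanolysed; the C5 configuration is deliberately left uncontrolled because step 13 is stereoconvergent.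

Step 13
Reactants: 16 (4S,7R,8R,9R,10R)‑5‑hydroperoxy‑9β‑(tert‑butyldimethylsilyloxy)‑4,10‑dimethyl‑13‑nor‑eudesman‑12,8‑olide (both C5 epimers)
Product: 19 (4S,5R,7R,8R,9S,10R)‑9‑(tert‑butyldimethylsilyloxy)‑5,10‑epoxy‑13‑nor‑germacran‑12,8‑olide, via trifluoroperacetate 17 (not isolated), via ketal trifluoroacetate 18 (not isolated)
Conditions: (CF3CO)2O, 2,6‑lutidine, CH2Cl2, −40 → 0 °C; then Et3SiH, BF3·OEt2, −78 → −20 °C
Reagents that add atoms: none
Why: Peracylation of the ring‑fusion hydroperoxide gives a trifluoroperacetate that ionises with concerted 1,2‑shift of C10 from C5 to oxygen (Criegee rearrangement; closest precedent: 9‑decalyl peresters giving 1‑acyloxy‑11‑oxabicyclo[4.4.1]undecanes), so that oxygen is inserted into the shared C5–C10 bond and both cyclohexanes of the decalin become the two oxepanes in one event (two 6→7 ring expansions; no tethered ring closure is involved). The ion pair collapses to the bridgehead ketal trifluoroacetate 18, which BF3·OEt2 re‑ionises to the bridgehead oxocarbenium ion that Et3SiH reduces (Lewis acid/silane reduction of a ketal ester, as used for bridged bicyclic hemiketals). C10 migrates with retention, so its configuration is carried over unchanged from step 7; the new C5–H centre has no choice, because the one‑atom oxygen bridge must be cis at both bridgeheads and hydride can only arrive on the exo face. For the same reason the step is stereoconvergent: both C5 epimers of 16 (cis‑ and trans‑fused) lose that centre in the cation and should give one product. The selectivity needed is migration of C10 rather than C4 or C6; it rests on C10 being the only fully substituted neighbour of C5 (C4 secondary, C6 primary), on the exo rotamer of the perester, which places O–O antiperiplanar to the ring‑fusion bond, and on the C9 oxygen being a silyl ether and not an ester, which keeps its inductive retardation of C10 small.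

Step 14
Reactants: 19 (4S,5R,7R,8R,9S,10R)‑9‑(tert‑butyldimethylsilyloxy)‑5,10‑epoxy‑13‑nor‑germacran‑12,8‑olide
Product: 22 (4S,5R,7R,8R,9S,10R)‑9‑(tert‑butyldimethylsilyloxy)‑5,10‑epoxygermacr‑11(13)‑en‑12,8‑olide, via Mannich base 20 (not isolated), via methiodide 21 (not isolated)
Conditions: LDA, THF, −78 °C; CH2=NMe2+ I−, −78 °C → rt; MeI, THF, rt; then aq. NaHCO3/CH2Cl2, rt
Reagents that add atoms: Eschenmoser's salt (N,N‑dimethylmethyleneiminium iodide), C=[N+](C)C.[I-]
Why: α‑Methylenation of the lactone by Mannich reaction of its lithium enolate with Eschenmoser's salt, quaternisation and E1cB elimination; the lactone α‑CH2 is the only enolisable position and no stereocentre is formed.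

Step 15
Reactants: 22 (4S,5R,7R,8R,9S,10R)‑9‑(tert‑butyldimethylsilyloxy)‑5,10‑epoxygermacr‑11(13)‑en‑12,8‑olide
Product: 23 (4S,5R,7R,8R,9S,10R)‑9‑hydroxy‑5,10‑epoxygermacr‑11(13)‑en‑12,8‑olide
Conditions: HF·pyridine, pyridine/THF, 0 °C → rt
Reagents that add atoms: none
Why: Si–O cleavage by HF·pyridine, to which the α‑methylene lactone and the ether bridge should be inert.

Step 16
Reactants: 23 (4S,5R,7R,8R,9S,10R)‑9‑hydroxy‑5,10‑epoxygermacr‑11(13)‑en‑12,8‑olide and 24 (R)‑2‑methylbutanoic acid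
Product: 26 (4S,5R,7R,8R,9S,10R)‑5,10‑epoxygermacr‑11(13)‑en‑12,8‑olid‑9‑yl (2R)‑2‑methylbutanoate (CNP0136059.1), via mixed anhydride 25 (not isolated)
Conditions: 24, 2,4,6‑trichlorobenzoyl chloride, Et3N, toluene, rt; then 23, DMAP, toluene, rt → 40 °C
Reagents that add atoms: none
Why: Yamaguchi esterification acylates the hindered secondary alcohol through the preformed mixed anhydride without enolising the α‑stereocentre of the acid; all ring stereocentres are untouched.

**Compound list**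

1 | cis‑2,6‑dimethylcyclohexanone (meso, 2R,6S) | C[C@H]1CCC[C@@H](C)C1=O | starting material
2 | lithium (6S)‑2,6‑dimethylcyclohex‑1‑en‑1‑olate | CC1=C(O[Li])[C@@H](C)CCC1 | intermediate
3 | (6S)‑2,6‑dimethylcyclohex‑1‑en‑1‑yl trifluoromethanesulfonate | CC1=C(OS(=O)(=O)C(F)(F)F)[C@@H](C)CCC1 | intermediate
4 | 2‑{[(6S)‑2,6‑dimethylcyclohex‑1‑en‑1‑yl]methyl}‑4,4,5,5‑tetramethyl‑1,3,2‑dioxaborolane | CC1=C(CB2OC(C)(C)C(C)(C)O2)[C@@H](C)CCC1 | intermediate
5 | (5R)‑5‑(hydroxymethyl)furan‑2(5H)‑one | O=C1O[C@@H](CO)C=C1 | starting material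
6 | (5R)‑5‑{[(tert‑butyldiphenylsilyl)oxy]methyl}furan‑2(5H)‑one | O=C1O[C@@H](CO[Si](c2ccccc2)(c2ccccc2)C(C)(C)C)C=C1 | intermediate
7 | (4S,5R)‑5‑{[(tert‑butyldiphenylsilyl)oxy]methyl}‑4‑ethenyloxolan‑2‑one | O=C1O[C@@H](CO[Si](c2ccccc2)(c2ccccc2)C(C)(C)C)[C@@H](C1)C=C | intermediate
8 | (4S,5R)‑4‑ethenyl‑5‑(hydroxymethyl)oxolan‑2‑one | O=C1O[C@@H](CO)[C@@H](C1)C=C | intermediate
9 | (2R,3S)‑3‑ethenyl‑5‑oxooxolane‑2‑carbaldehyde | O=C1O[C@@H](C=O)[C@@H](C1)C=C | intermediate
10 | (4S,5R)‑4‑ethenyl‑5‑{[(1S,3S)‑1,3‑dimethyl‑2‑methylidenecyclohexyl](hydroxy)methyl}oxolan‑2‑one, carbinol epimers | O=C1O[C@@H](C(O)[C@@]2(C)CCC[C@H](C)C2=C)[C@@H](C1)C=C | intermediate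
11 | (4S,5R)‑5‑[(1S,3S)‑1,3‑dimethyl‑2‑methylidenecyclohexane‑1‑carbonyl]‑4‑ethenyloxolan‑2‑one | O=C1O[C@@H](C(=O)[C@@]2(C)CCC[C@H](C)C2=C)[C@@H](C1)C=C | intermediate
12 | (4S,7S,8R,10S)‑4,10‑dimethyl‑9‑oxo‑13‑nor‑eudesm‑5‑en‑12,8‑olide | O=C1O[C@@H]2[C@@H](C1)C=C1[C@](C)(CCC[C@@H]1C)C2=O | intermediate
13 | (4S,7S,8R,9R,10S)‑9β‑hydroxy‑4,10‑dimethyl‑13‑nor‑eudesm‑5‑en‑12,8‑olide | O=C1O[C@@H]2[C@@H](C1)C=C1[C@](C)(CCC[C@@H]1C)[C@H]2O | intermediate
14 | (4S,7S,8R,9R,10S)‑9β‑(tert‑butyldimethylsilyloxy)‑4,10‑dimethyl‑13‑nor‑eudesm‑5‑en‑12,8‑olide | O=C1O[C@@H]2[C@@H](C1)C=C1[C@](C)(CCC[C@@H]1C)[C@H]2O[Si](C)(C)C(C)(C)C | intermediate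
15 | 5‑(triethylsilylperoxy) derivative of 14 (H at C6, both C5 epimers) | O=C1O[C@@H]2[C@@H](C1)CC1(OO[Si](CC)(CC)CC)[C@](C)(CCC[C@@H]1C)[C@H]2O[Si](C)(C)C(C)(C)C | intermediate
16 | (4S,7R,8R,9R,10R)‑5‑hydroperoxy‑9β‑(tert‑butyldimethylsilyloxy)‑4,10‑dimethyl‑13‑nor‑eudesman‑12,8‑olide, both C5 epimers | O=C1O[C@@H]2[C@@H](C1)CC1(OO)[C@](C)(CCC[C@@H]1C)[C@H]2O[Si](C)(C)C(C)(C)C | intermediate
17 | C5 trifluoroperacetate of 16 | O=C1O[C@@H]2[C@@H](C1)CC1(OOC(=O)C(F)(F)F)[C@](C)(CCC[C@@H]1C)[C@H]2O[Si](C)(C)C(C)(C)C | intermediate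
18 | 5‑(trifluoroacetoxy)‑9‑(tert‑butyldimethylsilyloxy)‑5,10‑epoxy‑13‑nor‑germacran‑12,8‑olide (bridgehead ketal ester, acyloxy exo) | C1C(=O)O[C@@H]2[C@@H]1C[C@@]1(OC(=O)C(F)(F)F)O[C@](C)(CCC[C@@H]1C)[C@H]2O[Si](C)(C)C(C)(C)C | intermediate
19 | (4S,5R,7R,8R,9S,10R)‑9‑(tert‑butyldimethylsilyloxy)‑5,10‑epoxy‑13‑nor‑germacran‑12,8‑olide | C1C(=O)O[C@@H]2[C@@H]1C[C@H]1O[C@](C)(CCC[C@@H]1C)[C@H]2O[Si](C)(C)C(C)(C)C | intermediate
20 | 11‑[(dimethylamino)methyl] derivative of 19 (C11 epimers) | CN(C)CC1C(=O)O[C@@H]2[C@@H]1C[C@H]1O[C@](C)(CCC[C@@H]1C)[C@H]2O[Si](C)(C)C(C)(C)C | intermediate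
21 | trimethylammonium iodide of 20 | C[N+](C)(C)CC1C(=O)O[C@@H]2[C@@H]1C[C@H]1O[C@](C)(CCC[C@@H]1C)[C@H]2O[Si](C)(C)C(C)(C)C.[I-] | intermediate
22 | (4S,5R,7R,8R,9S,10R)‑9‑(tert‑butyldimethylsilyloxy)‑5,10‑epoxygermacr‑11(13)‑en‑12,8‑olide | C=C1C(=O)O[C@@H]2[C@@H]1C[C@H]1O[C@](C)(CCC[C@@H]1C)[C@H]2O[Si](C)(C)C(C)(C)C | intermediate
23 | (4S,5R,7R,8R,9S,10R)‑9‑hydroxy‑5,10‑epoxygermacr‑11(13)‑en‑12,8‑olide | C=C1C(=O)O[C@@H]2[C@@H]1C[C@H]1O[C@](C)(CCC[C@@H]1C)[C@H]2O | intermediate
24 | (R)‑2‑methylbutanoic acid | CC[C@@H](C)C(=O)O | starting material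
25 | (R)‑2‑methylbutanoic 2,4,6‑trichlorobenzoic anhydride | CC[C@@H](C)C(=O)OC(=O)c1c(Cl)cc(Cl)cc1Cl | intermediate
26 | (4S,5R,7R,8R,9S,10R)‑5,10‑epoxygermacr‑11(13)‑en‑12,8‑olid‑9‑yl (2R)‑2‑methylbutanoate | C=C1C(=O)O[C@@H]2[C@@H]1C[C@H]1O[C@](C)(CCC[C@@H]1C)[C@H]2OC(=O)[C@H](C)CC | target

**Count and risks**

Total steps: 16. Longest linear sequence: 14 steps (5 → 26, steps 3–16); the ring A branch (steps 1–2) joins at step 7.

Steps most likely to fail:

1. Step 13. The 1,2‑shift may not discriminate sharply enough between C10 and the secondary C4 (leak into the ring‑A‑expanded isomer), and the strained bridgehead cation may lose a proton or reopen faster than it takes hydride from the silane. The fallback below answers the capture problem and allows a regioisomer to be removed at an isolable stage; it does not cure a strong preference for C4 migration. Fallback: setting out from hydroperoxide 16, acetic anhydride/DMAP/pyridine should give the peracetate F1, which on warming in CH2Cl2 rearranges in the classical two‑stage manner to the isolable bridgehead ketal acetate F2; any ring‑A‑expanded regioisomer is separated at this point. Thiolysis with PhSH/BF3·OEt2 at low temperature captures the cation with a small sulfur nucleophile as the bridgehead O,S‑ketal F3. Bu3SnH/AIBN in benzene at 80 °C then delivers the C5 hydrogen to a bridgehead α‑alkoxy radical, which has no planarity requirement, and the route is rejoined at 19.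

2. Step 9. Metathesis may stall at the ruthenium alkylidene of the vinyl group because the exocyclic 1,1‑disubstituted alkene, flanked by quaternary C10 and C4, is too hindered to engage, so that intermolecular cross‑metathesis takes over. Fallback: setting out from alcohol 10, silylation (TBSOTf, 2,6‑lutidine) gives the silyl ether F4; ozonolysis of both alkenes (O3, then Me2S) gives the keto‑aldehyde F5. Intramolecular McMurry coupling (TiCl3/Zn–Cu, DME, reflux) closes ring B as the C5=C6 alkene F6. HF·pyridine frees the alcohol F7 (C9 epimers), and Dess–Martin oxidation rejoins the route at ketone 12.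

3. Step 7. The tetrasubstituted allylboronate may add too slowly, so that the α‑acyloxy aldehyde epimerises or decomposes first, or discrimination between the two faces of ring A may be incomplete. Fallback: setting out from ketone 1 (converted into enolate 2 as in step 1) and aldehyde 9, aldol addition at −78 °C should form the same quaternary C10–C9 bond anti to the C4 methyl and give the β‑hydroxy ketone F8. Takai–Lombardo methylenation (Zn, CH2Br2, TiCl4) of the hindered ring ketone, which leaves the lactone untouched, rejoins the route at 10.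

**Further compounds**

F1 | step 13 | C5 peracetate of 16 | O=C1O[C@@H]2[C@@H](C1)CC1(OOC(C)=O)[C@](C)(CCC[C@@H]1C)[C@H]2O[Si](C)(C)C(C)(C)C
F2 | step 13 | 5‑acetoxy‑9‑(tert‑butyldimethylsilyloxy)‑5,10‑epoxy‑13‑nor‑germacran‑12,8‑olide (bridgehead ketal acetate) | C1C(=O)O[C@@H]2[C@@H]1C[C@@]1(OC(C)=O)O[C@](C)(CCC[C@@H]1C)[C@H]2O[Si](C)(C)C(C)(C)C
F3 | step 13 | 5‑(phenylsulfanyl)‑9‑(tert‑butyldimethylsilyloxy)‑5,10‑epoxy‑13‑nor‑germacran‑12,8‑olide (bridgehead O,S‑ketal) | C1C(=O)O[C@@H]2[C@@H]1C[C@@]1(Sc3ccccc3)O[C@](C)(CCC[C@@H]1C)[C@H]2O[Si](C)(C)C(C)(C)C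
F4 | step 9 | tert‑butyldimethylsilyl ether of 10 (C9 epimers) | O=C1O[C@@H](C(O[Si](C)(C)C(C)(C)C)[C@@]2(C)CCC[C@H](C)C2=C)[C@@H](C1)C=C
F5 | step 9 | keto‑aldehyde from F4 (ring ketone at C5, formyl at C6) | O=C1O[C@@H](C(O[Si](C)(C)C(C)(C)C)[C@@]2(C)CCC[C@H](C)C2=O)[C@@H](C1)C=O
F6 | step 9 | 9‑(tert‑butyldimethylsilyloxy)‑4,10‑dimethyl‑13‑nor‑eudesm‑5‑en‑12,8‑olide (C9 epimers) | O=C1O[C@@H]2[C@@H](C1)C=C1[C@](C)(CCC[C@@H]1C)C2O[Si](C)(C)C(C)(C)C
F7 | step 9 | 9‑hydroxy‑4,10‑dimethyl‑13‑nor‑eudesm‑5‑en‑12,8‑olide (C9 epimers) | O=C1O[C@@H]2[C@@H](C1)C=C1[C@](C)(CCC[C@@H]1C)C2O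
F8 | step 7 | (4S,5R)‑4‑ethenyl‑5‑{[(1R,3S)‑1,3‑dimethyl‑2‑oxocyclohexyl](hydroxy)methyl}oxolan‑2‑one (C9 epimers) | O=C1O[C@@H](C(O)[C@@]2(C)CCC[C@H](C)C2=O)[C@@H](C1)C=C
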